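**Strategy.** The 18-membered ring is opened at the diaryl ether bond between the ring A oxygen, which sits between the OMe carbon and the carbon carrying the CH2CH2 arm to ring D, and C-3 of the meta-linked ring B. Ring B has no activating substituent, so a Cr(CO)3 unit is installed on a 3-fluorophenyl fragment before assembly. The crowded ring A phenoxide then displaces fluoride from the complexed ring, making the C–O bond and the macrocycle in one operation. The precursor is the open-chain A–D–C–B tetra-aryl with a free ring A phenol, benzyl ethers on the other two phenols and (η6-fluoroarene)Cr(CO)3 on ring B.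

Key step: step 17

Remarks on the chemistry:
- The target is achiral. Complexes 20–25 carry Cr(CO)3 on a meta-disubstituted ring and are planar-chiral racemates; this is of no consequence because the metal is removed in step 18.
- In the SMILES the Cr(CO)3 unit is written as separate components; it is η6-bound to the fluorophenyl ring (ring B in 25).
- The structures of precursor 24 and product 25 were checked atom by atom against the target and needed no correction.
- Design choices on the way to 24: the nucleophilic ring A oxygen travels as a MOM acetal, which also directs the lithiation and is cleaved by acid that the complex tolerates. Ring D arrives already carrying its phosphonate. Both bridges are saturated before cyclisation.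
- Compounds 1, 8, 10, 17 and 19 are taken to be catalogue materials.

Step 1
Reactants: 1 isovanillin (3-hydroxy-4-methoxybenzaldehyde)
Product: 2 4-methoxy-3-(methoxymethoxy)benzaldehyde
Conditions: MOMCl, K2CO3, acetone, 0 °C → rt
Reagents that add atoms: chloromethyl methyl ether (MOMCl), COCCl
Why: Williamson-type O-alkylation of the phenoxide with the reactive α-chloro ether masks the future nucleophilic oxygen of ring A as a MOM acetal.

Step 2
Reactants: 2 4-methoxy-3-(methoxymethoxy)benzaldehyde
Product: 4 4-methoxy-3-(methoxymethoxy)phenol, via aryl formate 3 (not isolated)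
Conditions: mCPBA, CH2Cl2, rt; aq. NaHCO3 wash; then K2CO3 (cat.), MeOH, rt
Reagents that add atoms: 3-chloroperoxybenzoic acid (mCPBA), O=C(OO)c1cccc(Cl)c1
Why: Baeyer–Villiger oxidation of the electron-rich benzaldehyde proceeds with aryl migration to the formate, which is methanolysed to the phenol that becomes the ring A hydroxyl of the target.

Step 3
Reactants: 4 4-methoxy-3-(methoxymethoxy)phenol
Product: 5 4-(benzyloxy)-1-methoxy-2-(methoxymethoxy)benzene
Conditions: BnBr, K2CO3, DMF, rt
Reagents that add atoms: benzyl bromide, BrCc1ccccc1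
Why: Williamson ether synthesis installs benzyl as the permanent group on the ring A hydroxyl, orthogonal to the MOM acetal.

Step 4
Reactants: 5 4-(benzyloxy)-1-methoxy-2-(methoxymethoxy)benzene
Product: 7 6-(benzyloxy)-3-methoxy-2-(methoxymethoxy)benzaldehyde, via aryllithium 6 (not isolated)
Conditions: n-BuLi, TMEDA, THF, −20 → 0 °C; then DMF, −78 °C → rt; aq. NH4Cl
Reagents that add atoms: N,N-dimethylformamide, CN(C)C=O
Why: Directed ortho-metalation occurs at the only carbon flanked by two oxygen directors (OMOM and OBn; the other ortho position of OMOM is blocked by OMe), and formylation of the aryllithium with DMF places the one-carbon handle at the tetrasubstituted position.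

Step 5
Reactants: 8 methyl 3,4-dihydroxybenzoate
Product: 9 methyl 4-(benzyloxy)-3-hydroxybenzoate
Conditions: BnBr (1 equiv), K2CO3 (1 equiv), acetone, rt
Reagents that add atoms: benzyl bromide, BrCc1ccccc1
Why: Williamson ether synthesis made regioselective by acidity, since the 4-OH para to the ester is deprotonated preferentially by one equivalent of weak base and the 3-OH stays free.

Step 6
Reactants: 9 methyl 4-(benzyloxy)-3-hydroxybenzoate; 10 diethyl (4-bromobenzyl)phosphonate
Product: 11 methyl 4-(benzyloxy)-3-{4-[(diethoxyphosphoryl)methyl]phenoxy}benzoate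
Conditions: CuI (cat.), N,N-dimethylglycine·HCl (cat.), Cs2CO3, 1,4-dioxane, 100 °C
Reagents that add atoms: none
Why: Copper-catalysed Ullmann-type O-arylation of a phenol with an aryl bromide under amino acid ligand acceleration tolerates the ortho-alkoxy phenol, the ester and the phosphonate, and brings in ring D with its olefination handle in place.

Step 7
Reactants: 11 methyl 4-(benzyloxy)-3-{4-[(diethoxyphosphoryl)methyl]phenoxy}benzoate; 7 6-(benzyloxy)-3-methoxy-2-(methoxymethoxy)benzaldehyde
Product: 12 methyl 4-(benzyloxy)-3-(4-{(E)-2-[6-(benzyloxy)-3-methoxy-2-(methoxymethoxy)phenyl]ethenyl}phenoxy)benzoate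
Conditions: NaH (added last to the mixture of 11 and 7), THF, 0 °C → rt
Reagents that add atoms: none
Why: Horner–Wadsworth–Emmons olefination of the non-enolisable 2,6-dialkoxybenzaldehyde with the benzylic phosphonate carbanion should give the (E)-stilbene, the aldehyde trapping the carbanion faster than the aryl ester can.

Step 8
Reactants: 12 the (E)-stilbene ester
Product: 13 methyl 4-(benzyloxy)-3-(4-{2-[6-(benzyloxy)-3-methoxy-2-(methoxymethoxy)phenyl]ethyl}phenoxy)benzoate
Conditions: TsNHNH2, NaOAc, DME–H2O, reflux
Reagents that add atoms: none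
Why: Diimide reduction transfers H2 to the stilbene C=C in a concerted syn fashion and leaves the benzyl ethers, the MOM acetal and the ester untouched, which hydrogenation over palladium would not guarantee.

Step 9
Reactants: 13 the bibenzyl ester
Product: 14 [4-(benzyloxy)-3-(4-{2-[6-(benzyloxy)-3-methoxy-2-(methoxymethoxy)phenyl]ethyl}phenoxy)phenyl]methanol
Conditions: LiAlH4, THF, 0 °C
Reagents that add atoms: none
Why: Hydride reduction of the aryl ester gives the primary benzylic alcohol, the ethers and the acetal being inert.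

Step 10
Reactants: 14 the ring C benzylic alcohol
Product: 16 [4-(benzyloxy)-3-(4-{2-[6-(benzyloxy)-3-methoxy-2-(methoxymethoxy)phenyl]ethyl}phenoxy)benzyl]triphenylphosphonium bromide, via benzylic bromide 15 (not isolated)
Conditions: CBr4, PPh3, CH2Cl2, 0 °C; then PPh3, toluene, 90 °C
Reagents that add atoms: carbon tetrabromide, BrC(Br)(Br)Br; triphenylphosphine, c1ccc(cc1)P(c1ccccc1)c1ccccc1
Why: Appel bromination under neutral conditions spares the MOM acetal, and SN2 quaternisation of the reactive benzylic bromide with PPh3 gives the Wittig salt.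

Step 11
Reactants: 17 3-fluorobenzaldehyde
Product: 18 1-(dimethoxymethyl)-3-fluorobenzene
Conditions: HC(OMe)3, MeOH, TsOH (cat.), rt
Reagents that add atoms: trimethyl orthoformate, COC(OC)OC
Why: Acid-catalysed acetalisation, driven by the orthoformate as water scavenger, masks the aldehyde, which would not survive thermal complexation.

Step 12
Reactants: 18 1-(dimethoxymethyl)-3-fluorobenzene; 19 Cr(CO)6
Product: 20 tricarbonyl[η6-1-(dimethoxymethyl)-3-fluorobenzene]chromium (racemic)
Conditions: Bu2O–THF, reflux, N2, dark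
Reagents that add atoms: none
Why: Thermal ligand exchange replaces three CO ligands of Cr(CO)6 by the η6-arene, and since this fragment holds a single arene the metal is placed unambiguously on the future ring B.

Step 13
Reactants: 20 the acetal complex
Product: 21 tricarbonyl(η6-3-fluorobenzaldehyde)chromium (racemic)
Conditions: aq. HCl, THF, rt, N2, dark
Reagents that add atoms: water, O
Why: Acid-catalysed acetal hydrolysis, to which (η6-arene)Cr(CO)3 complexes are stable when air and light are excluded.

Step 14
Reactants: 16 the ring C phosphonium bromide; 21 tricarbonyl(η6-3-fluorobenzaldehyde)chromium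
Product: 22 Cr(CO)3 complex (metal on the fluorophenyl ring) of 1-(benzyloxy)-2-(4-{2-[6-(benzyloxy)-3-methoxy-2-(methoxymethoxy)phenyl]ethyl}phenoxy)-4-[2-(3-fluorophenyl)ethenyl]benzene, E/Z mixture
Conditions: NaN(SiMe3)2 (slightly less than 1 equiv), THF, −78 °C; then 21, −78 → 0 °C, N2, dark
Reagents that add atoms: none
Why: Wittig olefination of the complexed, strongly electrophilic aldehyde with the preformed semi-stabilised benzylic ylide leaves no free base to displace the activated fluoride, and the alkene geometry is irrelevant because the double bond is reduced next.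

Step 15
Reactants: 22 the stilbene complex
Product: 23 Cr(CO)3 complex (metal on the fluorophenyl ring) of 1-(benzyloxy)-2-(4-{2-[6-(benzyloxy)-3-methoxy-2-(methoxymethoxy)phenyl]ethyl}phenoxy)-4-[2-(3-fluorophenyl)ethyl]benzene
Conditions: KO2CN=NCO2K, AcOH, THF–MeOH, rt, N2, dark
Reagents that add atoms: none
Why: Diimide reduction of the C=C, with diimide released at room temperature by protonation and decarboxylation of the azodicarboxylate salt, avoids heat, hydrogenation catalysts and nucleophilic hydrazides, so the Cr(CO)3 unit, the C–F bond and both benzyl ethers should be retained.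

Step 16
Reactants: 23 the MOM-protected seco complex
Product: 24 Cr(CO)3 complex (metal on the fluorophenyl ring B) of 3-(benzyloxy)-2-{2-[4-(2-(benzyloxy)-5-[2-(3-fluorophenyl)ethyl]phenoxy)phenyl]ethyl}-6-methoxyphenol
Conditions: HCl, MeOH–THF, 40 °C, N2, dark
Reagents that add atoms: none
Why: Acid-catalysed methanolysis of the MOM acetal frees only the ring A phenol, the benzyl ethers and the acid-stable arene–Cr(CO)3 unit being unaffected.

Step 17
Reactants: 24 the seco phenol complex
Product: 25 ring B η6-Cr(CO)3 complex of the dibenzyl ether of the target macrocycle (benzyl on the ring A and ring C hydroxyls)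
Conditions: Cs2CO3, DMF (degassed, amine-free), 60 °C, slow addition at high dilution, N2, dark
Reagents that add atoms: none
Why: The caesium phenoxide of ring A adds to the fluorine-bearing carbon of ring B on the face away from the metal, giving an anionic η5-cyclohexadienyl intermediate whose charge is absorbed by the Cr(CO)3 unit, and loss of fluoride restores the η6-arene (addition–elimination SNAr). The closest known reactions are intermolecular aryl ether formation from phenoxides and (η6-fluoroarene)Cr(CO)3 complexes, and macrocyclic diaryl ether closures on cationic arene–ruthenium complexes. The 18-membered ring is closed by intramolecular attack of the tethered oxygen at an sp2 carbon whose leaving group lies outside the new ring, and high dilution favours this unimolecular path over chain growth. No stereocentre is formed, and the planar chirality of the complex disappears on decomplexation. Site selectivity is secured because ring B is the only complexed and the only fluorinated arene, and the ring A hydroxyl is the only free phenol. The di-ortho-substituted phenoxide is acceptable because it attacks an unhindered ring carbon directly and does not have to enter the coordination sphere of a coupling catalyst.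

Step 18
Reactants: 25 the macrocyclic complex
Product: 26 dibenzyl ether of the target macrocycle
Conditions: I2, THF, 0 °C → rt; aq. Na2S2O3
Reagents that add atoms: none
Why: Oxidative decomplexation, in which iodine oxidises zerovalent chromium and releases the arene and CO, while I2 alone should not iodinate the alkyl aryl ether rings.

Step 19
Reactants: 26 the dibenzyl macrocycle
Product: 27 CNP0179896.0 (target)
Conditions: H2 (1 atm), Pd/C (10% palladium on carbon), EtOAc–MeOH, rt
Reagents that add atoms: none
Why: Catalytic hydrogenolysis cleaves both benzyl aryl ethers, while the diaryl ethers, the methyl ether and the bibenzyl bridges are stable and no stereocentre is present.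

**Compound list**

1 | isovanillin (3-hydroxy-4-methoxybenzaldehyde) | COc1ccc(C=O)cc1O | starting material
2 | 4-methoxy-3-(methoxymethoxy)benzaldehyde | COCOc1cc(C=O)ccc1OC | intermediate
3 | 4-methoxy-3-(methoxymethoxy)phenyl formate | O=COc1ccc(OC)c(OCOC)c1 | intermediate (not isolated)
4 | 4-methoxy-3-(methoxymethoxy)phenol | COCOc1cc(O)ccc1OC | intermediate
5 | 4-(benzyloxy)-1-methoxy-2-(methoxymethoxy)benzene | COCOc1cc(OCc2ccccc2)ccc1OC | intermediate
6 | [6-(benzyloxy)-3-methoxy-2-(methoxymethoxy)phenyl]lithium | [Li]c1c(OCOC)c(OC)ccc1OCc1ccccc1 | intermediate (not isolated)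
7 | 6-(benzyloxy)-3-methoxy-2-(methoxymethoxy)benzaldehyde (ring A aldehyde) | COCOc1c(OC)ccc(OCc2ccccc2)c1C=O | intermediate
8 | methyl 3,4-dihydroxybenzoate | COC(=O)c1ccc(O)c(O)c1 | starting material
9 | methyl 4-(benzyloxy)-3-hydroxybenzoate (ring C phenol) | COC(=O)c1ccc(OCc2ccccc2)c(O)c1 | intermediate
10 | diethyl (4-bromobenzyl)phosphonate (ring D) | CCOP(=O)(Cc1ccc(Br)cc1)OCC | starting material
11 | methyl 4-(benzyloxy)-3-{4-[(diethoxyphosphoryl)methyl]phenoxy}benzoate | CCOP(=O)(Cc1ccc(Oc2cc(C(=O)OC)ccc2OCc2ccccc2)cc1)OCC | intermediate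
12 | methyl 4-(benzyloxy)-3-(4-{(E)-2-[6-(benzyloxy)-3-methoxy-2-(methoxymethoxy)phenyl]ethenyl}phenoxy)benzoate | COCOc1c(OC)ccc(OCc2ccccc2)c1/C=C/c1ccc(Oc2cc(C(=O)OC)ccc2OCc2ccccc2)cc1 | intermediate
13 | methyl 4-(benzyloxy)-3-(4-{2-[6-(benzyloxy)-3-methoxy-2-(methoxymethoxy)phenyl]ethyl}phenoxy)benzoate | COCOc1c(OC)ccc(OCc2ccccc2)c1CCc1ccc(Oc2cc(C(=O)OC)ccc2OCc2ccccc2)cc1 | intermediate
14 | [4-(benzyloxy)-3-(4-{2-[6-(benzyloxy)-3-methoxy-2-(methoxymethoxy)phenyl]ethyl}phenoxy)phenyl]methanol | COCOc1c(OC)ccc(OCc2ccccc2)c1CCc1ccc(Oc2cc(CO)ccc2OCc2ccccc2)cc1 | intermediate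
15 | 1-(benzyloxy)-2-(4-{2-[6-(benzyloxy)-3-methoxy-2-(methoxymethoxy)phenyl]ethyl}phenoxy)-4-(bromomethyl)benzene | COCOc1c(OC)ccc(OCc2ccccc2)c1CCc1ccc(Oc2cc(CBr)ccc2OCc2ccccc2)cc1 | intermediate (not isolated)
16 | [4-(benzyloxy)-3-(4-{2-[6-(benzyloxy)-3-methoxy-2-(methoxymethoxy)phenyl]ethyl}phenoxy)benzyl]triphenylphosphonium bromide | COCOc1c(OC)ccc(OCc2ccccc2)c1CCc1ccc(Oc2cc(C[P+](c3ccccc3)(c3ccccc3)c3ccccc3)ccc2OCc2ccccc2)cc1.[Br-] | intermediate
17 | 3-fluorobenzaldehyde | O=Cc1cccc(F)c1 | starting material
18 | 1-(dimethoxymethyl)-3-fluorobenzene | COC(OC)c1cccc(F)c1 | intermediate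
19 | Cr(CO)6 (hexacarbonylchromium) | [Cr].[C-]#[O+].[C-]#[O+].[C-]#[O+].[C-]#[O+].[C-]#[O+].[C-]#[O+] | starting material
20 | tricarbonyl[η6-1-(dimethoxymethyl)-3-fluorobenzene]chromium, racemic | COC(OC)c1cccc(F)c1.[Cr].[C-]#[O+].[C-]#[O+].[C-]#[O+] | intermediate
21 | tricarbonyl(η6-3-fluorobenzaldehyde)chromium, racemic | O=Cc1cccc(F)c1.[Cr].[C-]#[O+].[C-]#[O+].[C-]#[O+] | intermediate
22 | A–D–C–B stilbene, Cr(CO)3 on the fluorophenyl ring, MOM on ring A oxygen, E/Z mixture | COCOc1c(OC)ccc(OCc2ccccc2)c1CCc1ccc(Oc2cc(C=Cc3cccc(F)c3)ccc2OCc2ccccc2)cc1.[Cr].[C-]#[O+].[C-]#[O+].[C-]#[O+] | intermediate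
23 | A–D–C–B bis(bibenzyl), Cr(CO)3 on the fluorophenyl ring, MOM on ring A oxygen | COCOc1c(OC)ccc(OCc2ccccc2)c1CCc1ccc(Oc2cc(CCc3cccc(F)c3)ccc2OCc2ccccc2)cc1.[Cr].[C-]#[O+].[C-]#[O+].[C-]#[O+] | intermediate
24 | seco phenol: 3-(benzyloxy)-2-{2-[4-(2-(benzyloxy)-5-[2-(3-fluorophenyl)ethyl]phenoxy)phenyl]ethyl}-6-methoxyphenol, Cr(CO)3 on the fluorophenyl ring B | COc1ccc(OCc2ccccc2)c(CCc2ccc(Oc3cc(CCc4cccc(F)c4)ccc3OCc3ccccc3)cc2)c1O.[Cr].[C-]#[O+].[C-]#[O+].[C-]#[O+] | intermediate
25 | dibenzyl ether of the target macrocycle, η6-Cr(CO)3 on ring B | COc1ccc(OCc3ccccc3)c2c1Oc1cccc(c1)CCc1ccc(OCc3ccccc3)c(c1)Oc1ccc(cc1)CC2.[Cr].[C-]#[O+].[C-]#[O+].[C-]#[O+] | intermediate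
26 | dibenzyl ether of the target macrocycle | COc1ccc(OCc3ccccc3)c2c1Oc1cccc(c1)CCc1ccc(OCc3ccccc3)c(c1)Oc1ccc(cc1)CC2 | intermediate
27 | CNP0179896.0 | COc1ccc(O)c2c1Oc1cccc(c1)CCc1ccc(O)c(c1)Oc1ccc(cc1)CC2 | target

**Step count.** Total: 19 steps. Longest linear sequence: 14 steps (1 → 27 through steps 1–4, 7–10 and 14–19).

**Steps most likely to fail, with fallbacks**

Step 17. Ring closure may lose to intermolecular substitution and chain growth, or the metal may be shed under the basic conditions before the hindered phenoxide has added. The fallback activates ring B with a nitro group and removes it afterwards. It sets out from phosphonium salt 16. Wittig reaction with 3-fluoro-4-nitrobenzaldehyde (K2CO3, 18-crown-6, CH2Cl2) would give the nitro stilbene F1. Diimide reduction (KO2CN=NCO2K, AcOH, rt) would give the nitro bibenzyl F2, and HCl in MeOH the nitro seco phenol F3. Classical SNAr macrocyclisation (K2CO3, DMF, high dilution) would close the ring to the nitro macrocycle F4. Reduction with Fe and NH4Cl in EtOH–H2O would give the amino macrocycle F5, and reductive deamination with t-BuONO in DMF would return the route at dibenzyl macrocycle 26.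

Step 15. Reduction may stall, or be accompanied by loss of the Cr(CO)3 unit or by attack of reagent-derived nucleophiles at the activated C–F carbon. The fallback avoids the alkene altogether. It sets out from alcohol 14, from which bromide 15 would be isolated (CBr4, PPh3). Zinc insertion (Zn dust, LiCl, THF) would give the benzylic zinc bromide F6. Addition of this reagent to aldehyde complex 21 (THF, 0 °C) would give the secondary benzylic alcohol complex F7, a diastereomer mixture of no consequence. Ionic deoxygenation with Et3SiH and CF3CO2H in CH2Cl2 relies on the Cr(CO)3-stabilised benzylic cation and also cleaves the MOM acetal, so the route is rejoined at seco phenol 24.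

Step 6. The copper-catalysed coupling may stall with the ortho-substituted phenol, or the phosphonate may be degraded under prolonged heating with base. The fallback makes the ether by SNAr and introduces phosphorus afterwards. It sets out from phenol 9. Reaction with 4-fluorobenzaldehyde (K2CO3, DMF, 120 °C) would give the formyl diaryl ether F8, and NaBH4 in MeOH the benzylic alcohol F9. PBr3 in CH2Cl2 would give the benzylic bromide F10, and Arbuzov reaction with P(OEt)3 at 130 °C would return the route at phosphonate 11.

**Further compounds**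

F1 | step 17 | 1-(benzyloxy)-2-(4-{2-[6-(benzyloxy)-3-methoxy-2-(methoxymethoxy)phenyl]ethyl}phenoxy)-4-[2-(3-fluoro-4-nitrophenyl)ethenyl]benzene, E/Z mixture | COCOc1c(OC)ccc(OCc2ccccc2)c1CCc1ccc(Oc2cc(C=Cc3ccc([N+](=O)[O-])c(F)c3)ccc2OCc2ccccc2)cc1
F2 | step 17 | 1-(benzyloxy)-2-(4-{2-[6-(benzyloxy)-3-methoxy-2-(methoxymethoxy)phenyl]ethyl}phenoxy)-4-[2-(3-fluoro-4-nitrophenyl)ethyl]benzene | COCOc1c(OC)ccc(OCc2ccccc2)c1CCc1ccc(Oc2cc(CCc3ccc([N+](=O)[O-])c(F)c3)ccc2OCc2ccccc2)cc1
F3 | step 17 | 3-(benzyloxy)-2-{2-[4-(2-(benzyloxy)-5-[2-(3-fluoro-4-nitrophenyl)ethyl]phenoxy)phenyl]ethyl}-6-methoxyphenol | COc1ccc(OCc2ccccc2)c(CCc2ccc(Oc3cc(CCc4ccc([N+](=O)[O-])c(F)c4)ccc3OCc3ccccc3)cc2)c1O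
F4 | step 17 | dibenzyl ether of the target macrocycle with NO2 on ring B ortho to the new ether oxygen | COc1ccc(OCc3ccccc3)c2c1Oc1c([N+](=O)[O-])ccc(c1)CCc1ccc(OCc3ccccc3)c(c1)Oc1ccc(cc1)CC2
F5 | step 17 | dibenzyl ether of the target macrocycle with NH2 on ring B ortho to the new ether oxygen | COc1ccc(OCc3ccccc3)c2c1Oc1c(N)ccc(c1)CCc1ccc(OCc3ccccc3)c(c1)Oc1ccc(cc1)CC2
F6 | step 15 | [4-(benzyloxy)-3-(4-{2-[6-(benzyloxy)-3-methoxy-2-(methoxymethoxy)phenyl]ethyl}phenoxy)benzyl]zinc bromide | COCOc1c(OC)ccc(OCc2ccccc2)c1CCc1ccc(Oc2cc(C[Zn]Br)ccc2OCc2ccccc2)cc1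
F7 | step 15 | Cr(CO)3 complex (metal on the fluorophenyl ring) of 2-[4-(benzyloxy)-3-(4-{2-[6-(benzyloxy)-3-methoxy-2-(methoxymethoxy)phenyl]ethyl}phenoxy)phenyl]-1-(3-fluorophenyl)ethanol, diastereomer mixture | COCOc1c(OC)ccc(OCc2ccccc2)c1CCc1ccc(Oc2cc(CC(O)c3cccc(F)c3)ccc2OCc2ccccc2)cc1.[Cr].[C-]#[O+].[C-]#[O+].[C-]#[O+]
F8 | step 6 | methyl 4-(benzyloxy)-3-(4-formylphenoxy)benzoate | COC(=O)c1ccc(OCc2ccccc2)c(Oc2ccc(C=O)cc2)c1
F9 | step 6 | methyl 4-(benzyloxy)-3-[4-(hydroxymethyl)phenoxy]benzoate | COC(=O)c1ccc(OCc2ccccc2)c(Oc2ccc(CO)cc2)c1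
F10 | step 6 | methyl 4-(benzyloxy)-3-[4-(bromomethyl)phenoxy]benzoate | COC(=O)c1ccc(OCc2ccccc2)c(Oc2ccc(CBr)cc2)c1
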